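**Remarks.** α and β follow the usual flavan drawing (ring A left, O1 top right, β toward the viewer); in it the target is 2α-aryl, 3α-OH, 4β-aryl in the upper unit and 2β-aryl, 3α-OH, 4α-OH in the lower unit. Some CIP descriptors change between protected intermediates and the target through priority changes only (geometry unchanged); this is noted where it happens. "Ar*" in names means the (2S,3S,4R)-7,8-bis(benzyloxy)-2-[4-(benzyloxy)phenyl]-3,4-bis(tert-butyldimethylsilyloxy)chroman-6-yl group. Compound 20 is taken as the commercial THF solution.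

## Structural features

- The target is a dimer of two C6–C3–C6 flavans, each with a pyrogallol-type ring A (O1, 7-OH, 8-OH) and a 4-hydroxyphenyl ring B. The upper unit is a flavan-3-ol and the lower unit a flavan-3,4-diol.
- The units are joined by one bond from C4 of the upper ring C to C6 of the lower ring A. Upper C4 is therefore a diarylmethine stereocentre between two electron-rich arenes.
- There are six stereocentres in two contiguous triads. The upper C2/C3/C4 triad is 2,3-cis-3,4-trans (2R,3R,4S). The lower triad is 2,3-trans-3,4-cis (2S,3R,4R). The units are heterochiral at C2 but share 3R.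
- Fragile groups: the lower C4–OH is benzylic, para to 7-OH and ortho to O1, so it can ionise in acid and is at risk in hydrogenolysis. The 7,8-diols oxidise in base, and the 4'-OH allows C2 epimerisation through a quinone methide in base.
- The real difficulty is the interflavan bond. Pyrogallol-type rings are poor Friedel–Crafts nucleophiles, C6 must be chosen over C5 and over oxygen, the 4β configuration must be set on a 2,3-cis unit, and the lower unit has its own ionisable C4.
- Feature exploited: O1, C8a, ring A with its 7,8-oxygens, C4a, C4, C3 and C2 of the upper unit map exactly onto daphnetin (7,8-dihydroxycoumarin). Upper C4 is the β-carbon of that lactone and C2 is its carbonyl carbon. The interflavan bond can therefore be made by a catalytic asymmetric 1,4-addition, and the lactone then becomes ring C.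

## Logic of the disconnections

In one sentence: the intact lower flavan, as its 6-boronic acid 14, is added by rhodium-catalysed enantioselective 1,4-addition to the coumarin 16, whose lactone is afterwards turned into upper ring C.

- **26 ⇐ 25.** Six aryl O–benzyl bonds are cut. Benzyl is the one phenol protection that survives every step and leaves without acid or base. The demand is hydrogenolysis that spares the benzylic C4–OH of the lower unit.
- **25 ⇐ 24.** Two O–Si bonds on the lower 3,4-diol are cut. Fluoride removal avoids acid at the ionisable lower C4–O bond.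
- **24 ⇐ 23.** The O1–C2 bond of upper ring C is cut. This opens the ring to a phenol and a benzylic carbinol. The forward step must be an SN2 closure with inversion at C2 to give the 2,3-cis ring.
- **23 ⇐ 22.** The C2–H bond is cut, leaving an α-hydroxy aryl ketone. The forward reduction must be anti-selective, which the free C3–OH secures by chelation.
- **22 ⇐ 19 + 20.** The bond from C2 to ring B is cut and O1–C2 is reformed as a lactone. Ring B becomes a simple aryl Grignard reagent and the phenol is stored as the lactone. The demand is mono-addition at the carbonyl.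
- **19 ⇐ 17.** The C3–O bond is cut. In the rigid lactone the C4 aryl group shields one enolate face, so C3 is relayed from C4 as 3,4-trans.
- **17 ⇐ 14 + 16 (key).** The C4–C6 interflavan bond is cut at the coumarin stage. This splits the molecule into two halves of similar size, fixes regiochemistry at the boron-bearing carbon, and puts C4 under catalyst control instead of cation chemistry. The demand is enantioface-selective carborhodation of an electron-rich coumarin by a hindered arylboronic acid.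
- **16 ⇐ 15.** Two O–benzyl bonds; 15 is commercial.
- **14 ⇐ 11 ⇐ 10.** The C6–B bond and then two O–Si bonds are cut. Ipso borylation of the bromide carries the regiochemistry.
- **10 ⇐ 9.** The C3–O and C4–O bonds are cut. Syn-dihydroxylation anti to the C2 aryl group gives the 2,3-trans-3,4-cis triad from C2 alone.
- **9 ⇐ 8 ⇐ 7.** Dehydration and carbonyl reduction reach a flavanone whose only stereocentre is C2.
- **7 ⇐ 5 + 6.** The bond from C2 to ring B is cut. A catalytic asymmetric conjugate arylation of a chromone sets the lower C2.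
- **5 ⇐ 3 ⇐ 2 ⇐ 1.** The pyranone carbon, the bromine and two benzyl groups are removed, down to gallacetophenone 1. Bromination para to the free phenol places the future interflavan carbon unambiguously.

## Other disconnections considered

**Alternative 1:** Cut C4–C6 between two complete flavans, the route most chemists would draw first. Forward, the tri-O-benzyl all-cis flavan-3,4-diol A1 is ionised at C4 with a Lewis acid and trapped by the lower diol A2 in a Friedel–Crafts reaction to give 25. The pyrogallol-type ring of A2 is a weak π-nucleophile, and A2 carries the same ionisable C4–OH as A1, so electrophile and nucleophile roles cannot be assigned cleanly. Self-condensation, O-alkylation and attack at C5 compete, and the 4β configuration rests on substrate bias alone. The chosen plan fixes the regiochemistry with boron and C4 with a catalyst.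

**Alternative 2:** Cut C4–C4a of the upper ring C, reversing the roles of the rings. Forward, the trans-epoxy aryl ether A3 undergoes a 6-endo epoxide–arene cyclisation to 24; the cation at C4 is stabilised by the lower ring and the pyrogallol ether attacks intramolecularly. The idea is sound, but A3 contains a 2,4-dialkoxyphenyl epoxide that is prone to SN1 opening and hydride-shift rearrangement. Its three acyclic stereocentres also need an enone epoxidation, a reduction and an intermolecular Mitsunobu etherification first, which makes the route about two steps longer and more fragile.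

**Alternative 3:** Cut O1–C2 and C3–C4 together. Forward, the ortho-quinone methide from benzhydrol A4 reacts with the (Z)-enol acetate A5 in an inverse-demand hetero-Diels–Alder reaction to give the 3-O-acetate A6, setting three stereocentres at once. This is the shortest plan on paper, but the mechanism opposes every selectivity it needs. The enol oxygen polarises A5 toward the 2-acyloxy-3-aryl regiochemistry, the required exo approach of a Z-dienophile runs against the endo preference, and the absolute sense relative to the lower unit would need a catalyst to override both.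

Key step: step 11

## Route

Step 1
Reactants: 1 2',3',4'-trihydroxyacetophenone (gallacetophenone)
Product: 2 1-[3,4-bis(benzyloxy)-2-hydroxyphenyl]ethanone
Conditions: BnBr (2.1 equiv), K2CO3, DMF, 25–40 °C
Reagents that add atoms: benzyl bromide, BrCc1ccccc1
Why: Williamson etherification; the 2'-OH is hydrogen-bonded to the carbonyl group and least nucleophilic, so the 3'- and 4'-OH are benzylated selectively.

Step 2
Reactants: 2 1-[3,4-bis(benzyloxy)-2-hydroxyphenyl]ethanone
Product: 3 1-[3,4-bis(benzyloxy)-5-bromo-2-hydroxyphenyl]ethanone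
Conditions: NBS (1.05 equiv), MeCN, 0 °C to rt
Reagents that add atoms: N-bromosuccinimide, O=C1CCC(=O)N1Br
Why: Electrophilic aromatic bromination at the only position para to the free phenol and ortho to 4-OBn; this carbon becomes C6 of the lower unit, so the interflavan regiochemistry is fixed here.

Step 3
Reactants: 3 1-[3,4-bis(benzyloxy)-5-bromo-2-hydroxyphenyl]ethanone
Product: 5 7,8-bis(benzyloxy)-6-bromo-4H-chromen-4-one, via enaminone 4 (not isolated)
Conditions: Me2NCH(OMe)2, toluene, 100 °C; then conc. HCl, CH2Cl2, rt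
Reagents that add atoms: N,N-dimethylformamide dimethyl acetal, COC(OC)N(C)C
Why: Enaminone condensation at the methyl ketone, then acid-mediated oxa-Michael cyclisation and loss of dimethylamine (standard chromone synthesis).

Step 4
Reactants: 5 7,8-bis(benzyloxy)-6-bromo-4H-chromen-4-one; 6 4-(benzyloxy)phenylboronic acid
Product: 7 (2R)-7,8-bis(benzyloxy)-2-[4-(benzyloxy)phenyl]-6-bromochroman-4-one
Conditions: Pd(OCOCF3)2 (5 mol %), (S)-4-tert-butyl-2-(pyridin-2-yl)-4,5-dihydrooxazole (6 mol %), NH4PF6 (30 mol %), H2O (5 equiv), ClCH2CH2Cl, 60 °C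
Reagents that add atoms: none
Why: Palladium-catalysed asymmetric conjugate addition of an arylboronic acid to a chromone; the ligand enantiomer is chosen to deliver the aryl group to the face that gives 2R (2β-aryl), the (S)-ligand being expected by analogy with cyclic enones and the antipode used if a model shows the opposite sense. The divalent palladium catalyst leaves the aryl bromide untouched.

Step 5
Reactants: 7 (2R)-7,8-bis(benzyloxy)-2-[4-(benzyloxy)phenyl]-6-bromochroman-4-one
Product: 8 (2R,4R)-7,8-bis(benzyloxy)-2-[4-(benzyloxy)phenyl]-6-bromochroman-4-ol (2,4-cis)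
Conditions: NaBH4, THF/MeOH, 0 °C
Reagents that add atoms: none
Why: Ketone reduction by axial hydride attack should give mainly the 2,4-cis alcohol; the C4 configuration is irrelevant because it is removed in step 6.

Step 6
Reactants: 8 (2R,4R)-7,8-bis(benzyloxy)-2-[4-(benzyloxy)phenyl]-6-bromochroman-4-ol
Product: 9 (2R)-7,8-bis(benzyloxy)-2-[4-(benzyloxy)phenyl]-6-bromo-2H-chromene
Conditions: methyl N-(triethylammoniosulfonyl)carbamate (Burgess reagent), THF, 25–40 °C
Reagents that add atoms: none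
Why: Dehydration of an electron-rich benzylic alcohol through its sulfamate ester; only C3 carries β-hydrogens, so the alkene must form at C3=C4 and C2 is untouched.

Step 7
Reactants: 9 (2R)-7,8-bis(benzyloxy)-2-[4-(benzyloxy)phenyl]-6-bromo-2H-chromene
Product: 10 (2S,3R,4R)-7,8-bis(benzyloxy)-2-[4-(benzyloxy)phenyl]-6-bromochroman-3,4-diol (2,3-trans-3,4-cis)
Conditions: K2OsO4·2H2O (2 mol %), NMO, acetone/H2O, rt
Reagents that add atoms: N-methylmorpholine N-oxide, C[N+]1([O-])CCOCC1; water, O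
Why: Upjohn syn-dihydroxylation; osmium tetroxide adds to the face of C3=C4 anti to the C2 aryl group, so C2 relays both C3 and C4 (3α,4α-diol, 2β-aryl).

Step 8
Reactants: 10 (2S,3R,4R)-7,8-bis(benzyloxy)-2-[4-(benzyloxy)phenyl]-6-bromochroman-3,4-diol
Product: 11 (2S,3S,4R)-7,8-bis(benzyloxy)-2-[4-(benzyloxy)phenyl]-6-bromo-3,4-bis(tert-butyldimethylsilyloxy)chromane
Conditions: TBSOTf (3 equiv), 2,6-lutidine, CH2Cl2, 0 °C to rt
Reagents that add atoms: tert-butyldimethylsilyl trifluoromethanesulfonate, CC(C)(C)[Si](C)(C)OS(=O)(=O)C(F)(F)F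
Why: Silylation of both secondary alcohols; fluoride-labile protection avoids acid at the ionisable benzylic C4–O bond later. The C3 descriptor becomes S by priority only.

Step 9
Reactants: 11 (2S,3S,4R)-7,8-bis(benzyloxy)-2-[4-(benzyloxy)phenyl]-6-bromo-3,4-bis(tert-butyldimethylsilyloxy)chromane
Product: 14 Ar*-boronic acid, via aryllithium 12 (not isolated), via lithium triisopropoxyborate 13 (not isolated)
Conditions: n-BuLi, THF, −78 °C; B(OiPr)3, −78 °C to rt; aq. NH4Cl; used without chromatography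
Reagents that add atoms: triisopropyl borate, CC(C)OB(OC(C)C)OC(C)C; water, O
Why: Bromine–lithium exchange and borate trapping, then hydrolysis; ipso substitution keeps the C6 regiochemistry, and benzyl and silyl ethers tolerate n-BuLi at −78 °C.

Step 10
Reactants: 15 7,8-dihydroxycoumarin (daphnetin)
Product: 16 7,8-bis(benzyloxy)-2H-chromen-2-one
Conditions: BnBr (2.2 equiv), K2CO3, DMF, 50 °C
Reagents that add atoms: benzyl bromide, BrCc1ccccc1
Why: Williamson etherification of both phenols; the lactone is stable to carbonate in DMF.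

Step 11
Reactants: 14 Ar*-boronic acid; 16 7,8-bis(benzyloxy)-2H-chromen-2-one
Product: 17 (4R)-7,8-bis(benzyloxy)-4-Ar*-chroman-2-one (4β-aryl)
Conditions: Rh(acac)(C2H4)2 (5 mol %), (S)-SEGPHOS (5.5 mol %), 16 (2 equiv), 14 added slowly, dioxane/H2O 10:1, 60 °C
Reagents that add atoms: none
Why: Transmetalation of 14 gives an aryl complex of monovalent rhodium, which adds syn across C3=C4 of the coumarin with the aryl group going to C4; water protonates the resulting oxa-π-allyl rhodium enolate and regenerates the hydroxo complex. The closest known reaction type is the rhodium-catalysed asymmetric 1,4-addition of arylboronic acids to coumarins to give 4-arylchroman-2-ones (Hayashi–Miyaura reaction). The step closes no ring; it joins the two halves through the C4–C6 interflavan bond. The one new stereocentre, C4, is set by the chiral bisphosphine in the carborhodation step; the (S)-ligand is expected to deliver the aryl group to the β face by analogy with simple coumarins, and the antipode is used if a model shows the opposite sense. The stereocentres of 14 are remote from the reacting carbon, so catalyst control should dominate. Regiochemistry on the lower ring is fixed because the aryl group transfers from the boron-bearing carbon, and 1,4- over 1,2-addition follows from the soft aryl–rhodium species. The neutral, base-free medium keeps the lactone closed, and excess 16 with slow addition of 14 limits protodeboronation of the hindered ortho-alkoxy boronic acid. The product holds all atoms of the upper ring A, O1, C2, C3 and C4, with C3 and C2 placed for relay from C4.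

Step 12
Reactants: 17 (4R)-7,8-bis(benzyloxy)-4-Ar*-chroman-2-one
Product: 19 (3R,4R)-7,8-bis(benzyloxy)-3-hydroxy-4-Ar*-chroman-2-one (3,4-trans), via potassium enolate 18 (not isolated)
Conditions: KHMDS, THF, −78 °C; 2-(phenylsulfonyl)-3-phenyloxaziridine, −78 °C; aq. NH4Cl
Reagents that add atoms: 2-(phenylsulfonyl)-3-phenyloxaziridine, O=S(=O)(c1ccccc1)N1OC1c1ccccc1
Why: Enolate hydroxylation with an N-sulfonyloxaziridine; the oxidant approaches the planar lactone enolate anti to the C4 aryl group, so C4 relays C3 as 3α-OH.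

Step 13
Reactants: 19 (3R,4R)-7,8-bis(benzyloxy)-3-hydroxy-4-Ar*-chroman-2-one; 20 4-(benzyloxy)phenylmagnesium bromide
Product: 22 (2R,3R)-1-[4-(benzyloxy)phenyl]-3-[3,4-bis(benzyloxy)-2-hydroxyphenyl]-2-hydroxy-3-Ar*-propan-1-one, via Weinreb amide 21 (not isolated)
Conditions: MeNH(OMe)·HCl (3 equiv), i-PrMgCl (6 equiv), THF, −20 °C; then 20 (5 equiv), 0 °C to rt; aq. NH4Cl
Reagents that add atoms: none
Why: Aminolysis of the aryl lactone by the magnesium amide gives the Weinreb amide, and Grignard acylation stops at the ketone through the chelated tetrahedral intermediate. C3 is an alkoxide throughout and does not enolise, and the ring A phenol (future O1) is released.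

Step 14
Reactants: 22 (2R,3R)-1-[4-(benzyloxy)phenyl]-3-[3,4-bis(benzyloxy)-2-hydroxyphenyl]-2-hydroxy-3-Ar*-propan-1-one
Product: 23 (1S,2R,3R)-1-[4-(benzyloxy)phenyl]-3-[3,4-bis(benzyloxy)-2-hydroxyphenyl]-3-Ar*-propane-1,2-diol (1,2-anti)
Conditions: Zn(BH4)2, Et2O/THF, −20 °C; aq. NH4Cl
Reagents that add atoms: none
Why: Chelation-controlled reduction of an α-hydroxy ketone (Cram chelate model); zinc bridges the carbonyl and C2 hydroxy oxygens and hydride attacks from the side of the small substituent, giving the anti diol with 1S.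

Step 15
Reactants: 23 (1S,2R,3R)-1-[4-(benzyloxy)phenyl]-3-[3,4-bis(benzyloxy)-2-hydroxyphenyl]-3-Ar*-propane-1,2-diol
Product: 24 (2R,3R,4R)-7,8-bis(benzyloxy)-2-[4-(benzyloxy)phenyl]-4-Ar*-chroman-3-ol (2,3-cis-3,4-trans)
Conditions: PPh3, DIAD, THF, 0 °C
Reagents that add atoms: none
Why: Intramolecular Mitsunobu etherification; the phenol is the acidic partner and the benzylic carbinol is displaced in a 6-exo-tet SN2 closure with inversion, which turns the anti diol into the 2,3-cis ring and forms O1–C2.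

Step 16
Reactants: 24 (2R,3R,4R)-7,8-bis(benzyloxy)-2-[4-(benzyloxy)phenyl]-4-Ar*-chroman-3-ol
Product: 25 (2S,3R,4R)-7,8-bis(benzyloxy)-2-[4-(benzyloxy)phenyl]-6-[(2R,3R,4R)-7,8-bis(benzyloxy)-2-[4-(benzyloxy)phenyl]-3-hydroxychroman-4-yl]chroman-3,4-diol
Conditions: TBAF, THF, 0 °C to rt
Reagents that add atoms: none
Why: Fluoride desilylation under non-acidic conditions leaves the ionisable lower C4–O bond and all stereocentres untouched.

Step 17
Reactants: 25 (2S,3R,4R)-7,8-bis(benzyloxy)-2-[4-(benzyloxy)phenyl]-6-[(2R,3R,4R)-7,8-bis(benzyloxy)-2-[4-(benzyloxy)phenyl]-3-hydroxychroman-4-yl]chroman-3,4-diol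
Product: 26 (2S,3R,4R)-2-(4-hydroxyphenyl)-6-[(2R,3R,4S)-3,7,8-trihydroxy-2-(4-hydroxyphenyl)chroman-4-yl]chroman-3,4,7,8-tetrol (target)
Conditions: H2 (1 atm), Pd(OH)2/C, EtOAc/MeOH, rt, stopped at full debenzylation
Reagents that add atoms: none
Why: Catalytic hydrogenolysis of six aryl benzyl ethers, which should cleave much faster than the secondary benzylic C–O bonds in a neutral medium. The upper C4 descriptor changes from R to S by priority only.

## Compound list

1 | 2',3',4'-trihydroxyacetophenone | CC(=O)c1ccc(O)c(O)c1O | starting material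
2 | 1-[3,4-bis(benzyloxy)-2-hydroxyphenyl]ethanone | CC(=O)c1ccc(OCc2ccccc2)c(OCc2ccccc2)c1O | intermediate
3 | 1-[3,4-bis(benzyloxy)-5-bromo-2-hydroxyphenyl]ethanone | CC(=O)c1cc(Br)c(OCc2ccccc2)c(OCc2ccccc2)c1O | intermediate
4 | (E)-1-[3,4-bis(benzyloxy)-5-bromo-2-hydroxyphenyl]-3-(dimethylamino)prop-2-en-1-one | CN(C)/C=C/C(=O)c1cc(Br)c(OCc2ccccc2)c(OCc2ccccc2)c1O | intermediate
5 | 7,8-bis(benzyloxy)-6-bromo-4H-chromen-4-one | O=c1ccoc2c(OCc3ccccc3)c(OCc3ccccc3)c(Br)cc12 | intermediate
6 | 4-(benzyloxy)phenylboronic acid | OB(O)c1ccc(OCc2ccccc2)cc1 | starting material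
7 | (2R)-7,8-bis(benzyloxy)-2-[4-(benzyloxy)phenyl]-6-bromochroman-4-one | O=C1C[C@H](c2ccc(OCc3ccccc3)cc2)Oc2c(OCc3ccccc3)c(OCc3ccccc3)c(Br)cc12 | intermediate
8 | (2R,4R)-7,8-bis(benzyloxy)-2-[4-(benzyloxy)phenyl]-6-bromochroman-4-ol | O[C@@H]1C[C@H](c2ccc(OCc3ccccc3)cc2)Oc2c(OCc3ccccc3)c(OCc3ccccc3)c(Br)cc12 | intermediate
9 | (2R)-7,8-bis(benzyloxy)-2-[4-(benzyloxy)phenyl]-6-bromo-2H-chromene | Brc1cc2C=C[C@H](c3ccc(OCc4ccccc4)cc3)Oc2c(OCc2ccccc2)c1OCc1ccccc1 | intermediate
10 | (2S,3R,4R)-7,8-bis(benzyloxy)-2-[4-(benzyloxy)phenyl]-6-bromochroman-3,4-diol | Brc1cc2c(c(OCc3ccccc3)c1OCc1ccccc1)O[C@@H](c1ccc(OCc3ccccc3)cc1)[C@H](O)[C@@H]2O | intermediate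
11 | (2S,3S,4R)-7,8-bis(benzyloxy)-2-[4-(benzyloxy)phenyl]-6-bromo-3,4-bis(tert-butyldimethylsilyloxy)chromane | Brc1cc2c(c(OCc3ccccc3)c1OCc1ccccc1)O[C@@H](c1ccc(OCc3ccccc3)cc1)[C@H](O[Si](C)(C)C(C)(C)C)[C@@H]2O[Si](C)(C)C(C)(C)C | intermediate
12 | Ar*-lithium (6-lithio analogue of 11) | [Li]c1cc2c(c(OCc3ccccc3)c1OCc1ccccc1)O[C@@H](c1ccc(OCc3ccccc3)cc1)[C@H](O[Si](C)(C)C(C)(C)C)[C@@H]2O[Si](C)(C)C(C)(C)C | intermediate
13 | lithium Ar*-triisopropoxyborate | [Li+].CC(C)O[B-](OC(C)C)(OC(C)C)c1cc2c(c(OCc3ccccc3)c1OCc1ccccc1)O[C@@H](c1ccc(OCc3ccccc3)cc1)[C@H](O[Si](C)(C)C(C)(C)C)[C@@H]2O[Si](C)(C)C(C)(C)C | intermediate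
14 | Ar*-boronic acid | OB(O)c1cc2c(c(OCc3ccccc3)c1OCc1ccccc1)O[C@@H](c1ccc(OCc3ccccc3)cc1)[C@H](O[Si](C)(C)C(C)(C)C)[C@@H]2O[Si](C)(C)C(C)(C)C | intermediate
15 | 7,8-dihydroxy-2H-chromen-2-one (daphnetin) | O=c1ccc2ccc(O)c(O)c2o1 | starting material
16 | 7,8-bis(benzyloxy)-2H-chromen-2-one | O=c1ccc2ccc(OCc3ccccc3)c(OCc3ccccc3)c2o1 | intermediate
17 | (4R)-7,8-bis(benzyloxy)-4-Ar*-chroman-2-one | O=C1C[C@@H](c2cc3c(c(OCc4ccccc4)c2OCc2ccccc2)O[C@@H](c2ccc(OCc4ccccc4)cc2)[C@H](O[Si](C)(C)C(C)(C)C)[C@@H]3O[Si](C)(C)C(C)(C)C)c2ccc(OCc3ccccc3)c(OCc3ccccc3)c2O1 | intermediate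
18 | potassium enolate of 17 | [K+].[O-]C1=C[C@@H](c2cc3c(c(OCc4ccccc4)c2OCc2ccccc2)O[C@@H](c2ccc(OCc4ccccc4)cc2)[C@H](O[Si](C)(C)C(C)(C)C)[C@@H]3O[Si](C)(C)C(C)(C)C)c2ccc(OCc3ccccc3)c(OCc3ccccc3)c2O1 | intermediate
19 | (3R,4R)-7,8-bis(benzyloxy)-3-hydroxy-4-Ar*-chroman-2-one | O=C1[C@H](O)[C@@H](c2cc3c(c(OCc4ccccc4)c2OCc2ccccc2)O[C@@H](c2ccc(OCc4ccccc4)cc2)[C@H](O[Si](C)(C)C(C)(C)C)[C@@H]3O[Si](C)(C)C(C)(C)C)c2ccc(OCc3ccccc3)c(OCc3ccccc3)c2O1 | intermediate
20 | 4-(benzyloxy)phenylmagnesium bromide | Br[Mg]c1ccc(OCc2ccccc2)cc1 | starting material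
21 | (2R,3R)-3-[3,4-bis(benzyloxy)-2-hydroxyphenyl]-2-hydroxy-N-methoxy-N-methyl-3-Ar*-propanamide | CON(C)C(=O)[C@H](O)[C@@H](c2cc3c(c(OCc4ccccc4)c2OCc2ccccc2)O[C@@H](c2ccc(OCc4ccccc4)cc2)[C@H](O[Si](C)(C)C(C)(C)C)[C@@H]3O[Si](C)(C)C(C)(C)C)c1ccc(OCc2ccccc2)c(OCc2ccccc2)c1O | intermediate
22 | (2R,3R)-1-[4-(benzyloxy)phenyl]-3-[3,4-bis(benzyloxy)-2-hydroxyphenyl]-2-hydroxy-3-Ar*-propan-1-one | O=C(c1ccc(OCc2ccccc2)cc1)[C@H](O)[C@@H](c2cc3c(c(OCc4ccccc4)c2OCc2ccccc2)O[C@@H](c2ccc(OCc4ccccc4)cc2)[C@H](O[Si](C)(C)C(C)(C)C)[C@@H]3O[Si](C)(C)C(C)(C)C)c1ccc(OCc2ccccc2)c(OCc2ccccc2)c1O | intermediate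
23 | (1S,2R,3R)-1-[4-(benzyloxy)phenyl]-3-[3,4-bis(benzyloxy)-2-hydroxyphenyl]-3-Ar*-propane-1,2-diol | O[C@@H](c1ccc(OCc2ccccc2)cc1)[C@H](O)[C@@H](c2cc3c(c(OCc4ccccc4)c2OCc2ccccc2)O[C@@H](c2ccc(OCc4ccccc4)cc2)[C@H](O[Si](C)(C)C(C)(C)C)[C@@H]3O[Si](C)(C)C(C)(C)C)c1ccc(OCc2ccccc2)c(OCc2ccccc2)c1O | intermediate
24 | (2R,3R,4R)-7,8-bis(benzyloxy)-2-[4-(benzyloxy)phenyl]-4-Ar*-chroman-3-ol | O(Cc1ccccc1)c1ccc([C@H]2Oc3c(ccc(OCc4ccccc4)c3OCc3ccccc3)[C@H](c3cc4c(c(OCc5ccccc5)c3OCc3ccccc3)O[C@@H](c3ccc(OCc5ccccc5)cc3)[C@H](O[Si](C)(C)C(C)(C)C)[C@@H]4O[Si](C)(C)C(C)(C)C)[C@H]2O)cc1 | intermediate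
25 | (2S,3R,4R)-7,8-bis(benzyloxy)-2-[4-(benzyloxy)phenyl]-6-[(2R,3R,4R)-7,8-bis(benzyloxy)-2-[4-(benzyloxy)phenyl]-3-hydroxychroman-4-yl]chroman-3,4-diol | O(Cc1ccccc1)c1ccc([C@H]2Oc3c(ccc(OCc4ccccc4)c3OCc3ccccc3)[C@H](c3cc4c(c(OCc5ccccc5)c3OCc3ccccc3)O[C@@H](c3ccc(OCc5ccccc5)cc3)[C@H](O)[C@@H]4O)[C@H]2O)cc1 | intermediate
26 | (2S,3R,4R)-2-(4-hydroxyphenyl)-6-[(2R,3R,4S)-3,7,8-trihydroxy-2-(4-hydroxyphenyl)chroman-4-yl]chroman-3,4,7,8-tetrol | Oc1ccc([C@H]2Oc3c(ccc(O)c3O)[C@H](c3cc4c(c(O)c3O)O[C@@H](c3ccc(O)cc3)[C@H](O)[C@@H]4O)[C@H]2O)cc1 | target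

## Step count and least certain steps

Total: 17 steps. Longest linear sequence: 16 steps (steps 1–9, then 11–17); step 10 is the only side branch.

**Step 11 (key).** The 7-benzyloxy group donates into C4 of the coumarin, which slows carborhodation, while the hindered ortho-alkoxy boronic acid 14 can lose boron by protonolysis. The likely failure is low conversion with consumption of 14. Fallback: setting out from 14 and 16, an oxidative Heck coupling (Pd(OAc)2, 1,10-phenanthroline, O2, DMF) forms the same C4–C6 bond at the unsaturated level to give 7,8-bis(benzyloxy)-4-Ar*-2H-chromen-2-one F1. A copper hydride-catalysed asymmetric conjugate reduction of F1 (Cu(OAc)2·H2O, DTBM-SEGPHOS enantiomer chosen for the β-aryl product, (EtO)2MeSiH, t-BuOH, toluene) then sets C4 and returns to the route at 17.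

**Step 12.** The enolate of an aryl lactone can expel the phenoxide by β-elimination to a ketene, and facial selectivity may be incomplete if the C4 aryl group is not pseudo-axial. Fallback: setting out from 17, DIBAL reduction gives the lactol 7,8-bis(benzyloxy)-4-Ar*-chroman-2-ol F2. Dehydration (MsCl, Et3N) gives the enol ether (4R)-7,8-bis(benzyloxy)-4-Ar*-4H-chromene F3. Dihydroxylation (OsO4, NMO) anti to the C4 aryl group gives the lactol diol 7,8-bis(benzyloxy)-4-Ar*-chroman-2,3-diol F4, and selective lactol oxidation (Ag2CO3 on Celite, toluene, heat) returns to the route at 19.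

**Step 13.** The Grignard reagent may over-add to the ketone, or the hindered lactone may be only partly aminolysed in the one-pot sequence. Fallback: setting out from 19, silylation (TESOTf, 2,6-lutidine) gives the lactone (3R,4R)-7,8-bis(benzyloxy)-3-(triethylsilyloxy)-4-Ar*-chroman-2-one F7. Addition of 20 (1.1 equiv, −78 °C) opens it to the keto phenol (2R,3R)-1-[4-(benzyloxy)phenyl]-3-[3,4-bis(benzyloxy)-2-hydroxyphenyl]-2-(triethylsilyloxy)-3-Ar*-propan-1-one F8. Selective removal of the triethylsilyl group (PPTS, MeOH, 0 °C) returns to the route at 22.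

**Step 15.** The 4-benzyloxybenzylic oxyphosphonium ion may ionise before displacement, which erodes the inversion and gives some 2,3-trans ring; the C3 hydroxy group may also be activated. Fallback: setting out from 23, treatment with HC(OEt)3 and catalytic PPTS forms the cyclic orthoformate of the 1,2-diol, whose dioxolanylium ion is opened at the benzylic carbon by the phenol with inversion. This gives the 3-O-formate of 24, (2R,3R,4R)-7,8-bis(benzyloxy)-2-[4-(benzyloxy)phenyl]-4-Ar*-chroman-3-yl formate F5, and K2CO3 in MeOH returns to the route at 24.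

**Step 17.** Over-reduction is the risk: hydrogenolysis of the benzylic C4–OH of the lower unit, which is activated by the para and ortho oxygens, once the phenols are free. Fallback: setting out from 24, the order of the last two steps is reversed. Hydrogenolysis with the bulky silyl ether still on the lower C4 oxygen gives the hexaphenol (2R,3R,4S)-2-(4-hydroxyphenyl)-4-[(2S,3S,4R)-3,4-bis(tert-butyldimethylsilyloxy)-7,8-dihydroxy-2-(4-hydroxyphenyl)chroman-6-yl]chroman-3,7,8-triol F6. Desilylation with acetic acid-buffered TBAF under argon then returns to the route at 26.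

## Further compounds

F1 | step 11 | 7,8-bis(benzyloxy)-4-Ar*-2H-chromen-2-one | O=c1cc(-c2cc3c(c(OCc4ccccc4)c2OCc2ccccc2)O[C@@H](c2ccc(OCc4ccccc4)cc2)[C@H](O[Si](C)(C)C(C)(C)C)[C@@H]3O[Si](C)(C)C(C)(C)C)c2ccc(OCc3ccccc3)c(OCc3ccccc3)c2o1
F2 | step 12 | (4R)-7,8-bis(benzyloxy)-4-Ar*-chroman-2-ol (anomeric mixture) | OC1C[C@@H](c2cc3c(c(OCc4ccccc4)c2OCc2ccccc2)O[C@@H](c2ccc(OCc4ccccc4)cc2)[C@H](O[Si](C)(C)C(C)(C)C)[C@@H]3O[Si](C)(C)C(C)(C)C)c2ccc(OCc3ccccc3)c(OCc3ccccc3)c2O1
F3 | step 12 | (4R)-7,8-bis(benzyloxy)-4-Ar*-4H-chromene | C1=C[C@@H](c2cc3c(c(OCc4ccccc4)c2OCc2ccccc2)O[C@@H](c2ccc(OCc4ccccc4)cc2)[C@H](O[Si](C)(C)C(C)(C)C)[C@@H]3O[Si](C)(C)C(C)(C)C)c2ccc(OCc3ccccc3)c(OCc3ccccc3)c2O1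
F4 | step 12 | (3R,4R)-7,8-bis(benzyloxy)-4-Ar*-chroman-2,3-diol (anomeric mixture) | OC1[C@H](O)[C@@H](c2cc3c(c(OCc4ccccc4)c2OCc2ccccc2)O[C@@H](c2ccc(OCc4ccccc4)cc2)[C@H](O[Si](C)(C)C(C)(C)C)[C@@H]3O[Si](C)(C)C(C)(C)C)c2ccc(OCc3ccccc3)c(OCc3ccccc3)c2O1
F7 | step 13 | (3R,4R)-7,8-bis(benzyloxy)-3-(triethylsilyloxy)-4-Ar*-chroman-2-one | O=C1[C@H](O[Si](CC)(CC)CC)[C@@H](c2cc3c(c(OCc4ccccc4)c2OCc2ccccc2)O[C@@H](c2ccc(OCc4ccccc4)cc2)[C@H](O[Si](C)(C)C(C)(C)C)[C@@H]3O[Si](C)(C)C(C)(C)C)c2ccc(OCc3ccccc3)c(OCc3ccccc3)c2O1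
F8 | step 13 | (2R,3R)-1-[4-(benzyloxy)phenyl]-3-[3,4-bis(benzyloxy)-2-hydroxyphenyl]-2-(triethylsilyloxy)-3-Ar*-propan-1-one | O=C(c1ccc(OCc2ccccc2)cc1)[C@H](O[Si](CC)(CC)CC)[C@@H](c2cc3c(c(OCc4ccccc4)c2OCc2ccccc2)O[C@@H](c2ccc(OCc4ccccc4)cc2)[C@H](O[Si](C)(C)C(C)(C)C)[C@@H]3O[Si](C)(C)C(C)(C)C)c1ccc(OCc2ccccc2)c(OCc2ccccc2)c1O
F5 | step 15 | (2R,3R,4R)-7,8-bis(benzyloxy)-2-[4-(benzyloxy)phenyl]-4-Ar*-chroman-3-yl formate | O(Cc1ccccc1)c1ccc([C@H]2Oc3c(ccc(OCc4ccccc4)c3OCc3ccccc3)[C@H](c3cc4c(c(OCc5ccccc5)c3OCc3ccccc3)O[C@@H](c3ccc(OCc5ccccc5)cc3)[C@H](O[Si](C)(C)C(C)(C)C)[C@@H]4O[Si](C)(C)C(C)(C)C)[C@H]2OC=O)cc1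
F6 | step 17 | (2R,3R,4S)-2-(4-hydroxyphenyl)-4-[(2S,3S,4R)-3,4-bis(tert-butyldimethylsilyloxy)-7,8-dihydroxy-2-(4-hydroxyphenyl)chroman-6-yl]chroman-3,7,8-triol | Oc1ccc([C@H]2Oc3c(ccc(O)c3O)[C@H](c3cc4c(c(O)c3O)O[C@@H](c3ccc(O)cc3)[C@H](O[Si](C)(C)C(C)(C)C)[C@@H]4O[Si](C)(C)C(C)(C)C)[C@H]2O)cc1
A1 | alternative 1 | (2R,3R,4R)-7,8-bis(benzyloxy)-2-[4-(benzyloxy)phenyl]chroman-3,4-diol | c1cc2c(c(OCc3ccccc3)c1OCc1ccccc1)O[C@H](c1ccc(OCc3ccccc3)cc1)[C@H](O)[C@@H]2O
A2 | alternative 1 | (2S,3R,4R)-7,8-bis(benzyloxy)-2-[4-(benzyloxy)phenyl]chroman-3,4-diol | c1cc2c(c(OCc3ccccc3)c1OCc1ccccc1)O[C@@H](c1ccc(OCc3ccccc3)cc1)[C@H](O)[C@@H]2O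
A3 | alternative 2 | trans-epoxide 2-[(R)-[4-(benzyloxy)phenyl][2,3-bis(benzyloxy)phenoxy]methyl]-3-Ar*-oxirane, configured for anti opening at the Ar*-bearing carbon | O(Cc1ccccc1)c1ccc(cc1)[C@@H](Oc1cccc(OCc2ccccc2)c1OCc1ccccc1)[C@@H]1O[C@H]1c1cc2c(c(OCc3ccccc3)c1OCc1ccccc1)O[C@@H](c1ccc(OCc3ccccc3)cc1)[C@H](O[Si](C)(C)C(C)(C)C)[C@@H]2O[Si](C)(C)C(C)(C)C
A4 | alternative 3 | [3,4-bis(benzyloxy)-2-hydroxyphenyl](Ar*)methanol (carbinol epimers, both give the same quinone methide) | OC(c1ccc(OCc2ccccc2)c(OCc2ccccc2)c1O)c1cc2c(c(OCc3ccccc3)c1OCc1ccccc1)O[C@@H](c1ccc(OCc3ccccc3)cc1)[C@H](O[Si](C)(C)C(C)(C)C)[C@@H]2O[Si](C)(C)C(C)(C)C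
A5 | alternative 3 | (Z)-2-[4-(benzyloxy)phenyl]ethenyl acetate | CC(=O)O/C=C\c1ccc(OCc2ccccc2)cc1
A6 | alternative 3 | (2R,3R,4R)-7,8-bis(benzyloxy)-2-[4-(benzyloxy)phenyl]-4-Ar*-chroman-3-yl acetate | O(Cc1ccccc1)c1ccc([C@H]2Oc3c(ccc(OCc4ccccc4)c3OCc3ccccc3)[C@H](c3cc4c(c(OCc5ccccc5)c3OCc3ccccc3)O[C@@H](c3ccc(OCc5ccccc5)cc3)[C@H](O[Si](C)(C)C(C)(C)C)[C@@H]4O[Si](C)(C)C(C)(C)C)[C@H]2OC(C)=O)cc1
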